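**Retrosynthetic overview**

1. Target 11 comes from LiAlH4 reduction of the all-trans diester 10. C2 and C3 are α to esters, so NaOMe equilibration sets them relative to C1; only C1 needs absolute control.
2. Diester 10 comes from hydrogenation (C3=C4 reduction plus loss of both benzyl groups) of the 1-aryl-1,2-dihydronaphthalene diester 8.
3. Compound 8 comes from the proposed new step: a chiral Brønsted acid-catalysed enantioselective protonative Friedel–Crafts cyclisation of the achiral (E,E)-bis(arylidene)succinate 7. This forms C1–C8a and sets C1.
4. Diene 7 comes from two Stobbe condensations of O-benzylvanillin 1 with dimethyl succinate 2.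
5. Ring order: both benzene rings are purchased; the central six-membered carbocycle is the only ring formed (step 5).

Assumption: the sense of induction of the new step cannot be predicted in advance. The route is written with the catalyst antipode that gives (1S)-8; both antipodes are equally accessible. Positions are numbered as in 1-aryltetralin (C1 bears the aryl group).

**Route**

Step 1
Reactants: 1, 4-(benzyloxy)-3-methoxybenzaldehyde (O-benzylvanillin); 2, dimethyl succinate
Product: 3, (E)-4-[4-(benzyloxy)-3-methoxyphenyl]-3-(methoxycarbonyl)but-3-enoic acid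
Conditions: NaOMe, MeOH, reflux; then aq. HCl
Reagents that add atoms: none (all heavy atoms come from 1 and 2)
Why: Stobbe condensation (aldol, paraconate lactonisation, E1cB ring opening) reliably gives the (E)-arylidene half-ester; no stereocentre is formed.

Step 2
Reactants: 3; 4, iodomethane
Product: 5, dimethyl (E)-2-[4-(benzyloxy)-3-methoxybenzylidene]succinate
Conditions: K2CO3, DMF, rt
Reagents that add atoms: iodomethane (4), CI
Why: SN2 O-alkylation of the carboxylate under mild base leaves the alkene geometry and the benzyl ether untouched.

Step 3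
Reactants: 5; 1, 4-(benzyloxy)-3-methoxybenzaldehyde
Product: 6, (2E,3E)-2,3-bis[4-(benzyloxy)-3-methoxybenzylidene]succinic acid monomethyl ester
Conditions: NaOMe, MeOH, reflux; then aq. HCl
Reagents that add atoms: none (all heavy atoms come from 5 and 1)
Why: A second Stobbe condensation at the remaining CH2 (lactonisation onto the conjugated ester, then E1cB opening) gives the (E,E)-diene half-ester, each aryl anti to its own carboxyl group.

Step 4
Reactants: 6; 4, iodomethane
Product: 7, dimethyl (2E,3E)-2,3-bis[4-(benzyloxy)-3-methoxybenzylidene]succinate (achiral, C2-symmetric)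
Conditions: K2CO3, DMF, rt
Reagents that add atoms: iodomethane (4), CI
Why: Carboxylate O-methylation (SN2) as in step 2; it makes the two halves equivalent, so either can act as electrophile in step 5.

Step 5
Reactants: 7
Product: 8, dimethyl (1S,2R)-7-(benzyloxy)-1-[4-(benzyloxy)-3-methoxyphenyl]-6-methoxy-1,2-dihydronaphthalene-2,3-dicarboxylate (1,2-trans)
Conditions: chiral IDPi acid (5 mol%; imidodiphosphorimidate from two 3,3'-bis[3,5-(CF3)2C6H3]-BINOL units with N-SO2C6F5 groups), dry CHCl3, 0 °C → rt
Reagents that add atoms: none (isomerisation)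
Why: Proposed new method: the confined, strongly acidic IDPi protonates the α-carbon of one cinnamate unit to give a p-benzyloxy-stabilised benzylic cation held as a contact ion pair in the chiral anion pocket; the other aryl ring, kept cis by its (E)-alkene, attacks para to its OMe through a six-membered transition state on one enantiotopic face (setting C1 and closing the ring), and rearomatisation returns the proton, with the C2 ester ending trans to the aryl group (it is reset in step 7 anyway); the closest known reactions are the racemic stoichiometric superacid (TfOH) cyclisation of 2,3-dibenzylidenesuccinates to trans-1-aryl-1,2-dihydronaphthalenes and IDPi/chiral phosphoric acid ion-pair catalysis of Nazarov, hydroarylation and Friedel–Crafts cyclisations.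

Step 6
Reactants: 8
Product: 9, dimethyl (1S,2R,3ξ)-7-hydroxy-1-(4-hydroxy-3-methoxyphenyl)-6-methoxy-1,2,3,4-tetrahydronaphthalene-2,3-dicarboxylate (C3 epimer mixture, 2,3-cis expected major)
Conditions: H2 (1 atm), 10% Pd/C, EtOAc–MeOH, rt
Reagents that add atoms: none (H2 only)
Why: Neutral heterogeneous hydrogenation saturates the cinnamate-type C3=C4 bond and hydrogenolyses both aryl benzyl ethers in one operation; base is deliberately avoided while C1–H is still allylic, and the uncontrolled C3 centre is corrected in step 7.

Step 7
Reactants: 9
Product: 10, dimethyl (1S,2R,3R)-7-hydroxy-1-(4-hydroxy-3-methoxyphenyl)-6-methoxy-1,2,3,4-tetrahydronaphthalene-2,3-dicarboxylate (all-trans)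
Conditions: NaOMe (excess), degassed MeOH, reflux; AcOH quench
Reagents that add atoms: none
Why: Thermodynamic epimerisation through the ester enolates: C2–H and C3–H are acidic while the diaryl-methine C1–H is not, so the mixture converges on the all-equatorial 1,2-trans-2,3-trans diester and the C1 configuration is relayed to C2 (R) and C3 (R).

Step 8
Reactants: 10
Product: 11, (+)-isolariciresinol, (1S,2R,3R)-7-hydroxy-1-(4-hydroxy-3-methoxyphenyl)-6-methoxy-1,2,3,4-tetrahydronaphthalene-2,3-dimethanol
Conditions: LiAlH4 (excess), THF, 0 °C → reflux; Rochelle salt / dilute HCl work-up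
Reagents that add atoms: none (hydride only)
Why: LiAlH4 reduction of both esters to primary alcohols; the phenols are only deprotonated and recovered on work-up, aryl methyl ethers are inert, and no stereocentre is touched.

**Compound list**

1 | 4-(benzyloxy)-3-methoxybenzaldehyde | O=Cc1ccc(OCc2ccccc2)c(OC)c1 | starting material
2 | dimethyl succinate | COC(=O)CCC(=O)OC | starting material
3 | (E)-4-[4-(benzyloxy)-3-methoxyphenyl]-3-(methoxycarbonyl)but-3-enoic acid | COC(=O)/C(=C/c1ccc(OCc2ccccc2)c(OC)c1)CC(=O)O | intermediate
4 | iodomethane | CI | starting material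
5 | dimethyl (E)-2-[4-(benzyloxy)-3-methoxybenzylidene]succinate | COC(=O)/C(=C/c1ccc(OCc2ccccc2)c(OC)c1)CC(=O)OC | intermediate
6 | (2E,3E)-2,3-bis[4-(benzyloxy)-3-methoxybenzylidene]succinic acid monomethyl ester | COC(=O)/C(=C/c1ccc(OCc2ccccc2)c(OC)c1)/C(=C\c1ccc(OCc2ccccc2)c(OC)c1)C(=O)O | intermediate
7 | dimethyl (2E,3E)-2,3-bis[4-(benzyloxy)-3-methoxybenzylidene]succinate | COC(=O)/C(=C/c1ccc(OCc2ccccc2)c(OC)c1)/C(=C\c1ccc(OCc2ccccc2)c(OC)c1)C(=O)OC | intermediate
8 | dimethyl (1S,2R)-7-(benzyloxy)-1-[4-(benzyloxy)-3-methoxyphenyl]-6-methoxy-1,2-dihydronaphthalene-2,3-dicarboxylate | COc1cc([C@H]2c3cc(OCc4ccccc4)c(OC)cc3C=C(C(=O)OC)[C@@H]2C(=O)OC)ccc1OCc1ccccc1 | intermediate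
9 | dimethyl (1S,2R,3ξ)-7-hydroxy-1-(4-hydroxy-3-methoxyphenyl)-6-methoxy-1,2,3,4-tetrahydronaphthalene-2,3-dicarboxylate (C3 mixture) | COc1cc([C@H]2c3cc(O)c(OC)cc3CC(C(=O)OC)[C@@H]2C(=O)OC)ccc1O | intermediate
10 | dimethyl (1S,2R,3R)-7-hydroxy-1-(4-hydroxy-3-methoxyphenyl)-6-methoxy-1,2,3,4-tetrahydronaphthalene-2,3-dicarboxylate | COc1cc([C@H]2c3cc(O)c(OC)cc3C[C@@H](C(=O)OC)[C@@H]2C(=O)OC)ccc1O | intermediate
11 | (+)-isolariciresinol | COc1cc([C@H]2c3cc(O)c(OC)cc3C[C@@H](CO)[C@@H]2CO)ccc1O | target

**Summary**

Total step count: 8. Longest linear sequence: 8 steps (fully linear; aldehyde 1 is used twice).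

Steps most likely to fail:

1. **Step 5 (proposed new enantioselective cyclisation).** Risks are insufficient acidity or turnover, low ee from a loose ion pair, and acid-induced benzyl loss or migration. Fallback (known chemistry, branching from 3):
   - Rh/chiral bisphosphine asymmetric hydrogenation of half-ester 3 to the (R)-2-arylmethylsuccinic acid monoester.
   - Ca(BH4)2 reduction and lactonisation to (R)-β-(4-benzyloxy-3-methoxybenzyl)-γ-butyrolactone.
   - LiHMDS aldol with 1 (trans), then TFA Friedel–Crafts cyclisation to the all-trans aryltetralin lactone.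
   - LiAlH4 reduction, then H2, Pd/C to give 11.
2. **Step 3 (second Stobbe condensation).** Risks are modest yield and E/Z mixtures. Fallback: build the symmetric diene by C–C homocoupling instead. Methyl (Z)-2-bromo-3-[4-(benzyloxy)-3-methoxyphenyl]acrylate (from the cinnamate by Br2 addition and Et3N dehydrobromination) undergoes Ni(0) reductive homocoupling (NiCl2(PPh3)2, Zn, Et4NI) with retention of geometry to give 7 directly.
3. **Step 7 (thermodynamic epimerisation).** Risks are incomplete convergence to the all-trans isomer and phenoxide side reactions. Fallback: set C3 kinetically. Hydrogenate 8 with a cationic Ir catalyst ([Ir(cod)(PCy3)(py)]PF6, H2, CH2Cl2), where the C2 ester directs H delivery syn to itself and gives the 2,3-trans diester with benzyl ethers intact; then LiAlH4 and a final H2, Pd/C debenzylation.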